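**Retrosynthetic overview**
1. The butenolide is formed last, by oxidative lactonisation of a (Z)-ene-1,4-diol after all base-mediated unmasking, so the epimerisable lactone carbon never meets base.
2. C12–C13: Negishi sp3–sp2 coupling of a C12 zinc reagent (decalin core) with an (E)-vinyl iodide side arm fixes the 13E olefin.
3. Core from (+)-larixol (rings A and B with C5, C6, C9, C10 bought): the side chain is cut back to C12 via the methyl ketone, a cyclic enol ether (sets 8α-O) and ozonolysis.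
4. C18: 6α-OH-directed 1,5-hydrogen transfer (hypoiodite ether), then RuO4, gives the 18,6α-lactone that masks both the acid and the 6-OH.
5. Side arm from methyl (R)-glycidate (future butenolide stereocentre) and propyne. Ring order: decalin (given), dihydropyran (temporary), ether/lactone bridge (temporary), butenolide (made, opened, re-formed last).

Assumption: (+)-larixol, methyl (R)-glycidate and 1-propynyllithium are bought; decalin atoms carry labdane numbers (C18 = the 4α carbon). The route is a paper design; it has not been run.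

**Step 1**
Reactants: 1 (+)-larixol
Product: 2 6α-hydroxy-14,15-dinorlabd-8(17)-en-13-one
Conditions: KMnO4, acetone/H2O, 0 °C to rt
Reagents that add atoms: none
Why: Permanganate degradation of the vinyl carbinol (dihydroxylation, then glycol cleavage) is faster than attack on the hindered exocyclic alkene and leaves C13 as the methyl ketone without touching a ring stereocentre.

**Step 2**
Reactants: 2 6α-hydroxy-14,15-dinorlabd-8(17)-en-13-one
Product: 3 8α,13-epoxy-14,15-dinorlabd-12-en-6α-ol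
Conditions: p-TsOH·H2O (cat.), MeNO2, rt
Reagents that add atoms: none
Why: Acid-catalysed cycloisomerisation: Markovnikov protonation gives the C8 cation, which the ketone oxygen captures on the equatorial α-face to give the trans-fused dihydropyran under thermodynamic control, setting C8 as 8α-O/8β-Me.

**Step 3**
Reactants: 3 8α,13-epoxy-14,15-dinorlabd-12-en-6α-ol
Product: 5 8α-acetoxy-13,14,15,16-tetranorlabdane-6α,12-diol, via acetoxy aldehyde 4 (not isolated)
Conditions: O3, CH2Cl2/MeOH, −78 °C; then NaBH4, −78 to 0 °C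
Reagents that add atoms: ozone, [O-][O+]=O
Why: Ozonolysis of the enol ether leaves C13 as an acetate on the tertiary 8α-oxygen and C12 as an aldehyde that NaBH4 reduces in the same pot, so the tertiary alcohol emerges already protected.

**Step 4**
Reactants: 5 8α-acetoxy-13,14,15,16-tetranorlabdane-6α,12-diol
Product: 6 12-bromo-6α-hydroxy-13,14,15,16-tetranorlabdan-8α-yl acetate
Conditions: CBr4, PPh3, CH2Cl2, 0 °C
Reagents that add atoms: carbon tetrabromide, BrC(Br)(Br)Br
Why: The Appel reaction is selective for the unhindered primary alcohol over the hindered equatorial 6α-OH and proceeds by SN2 at C12 with no stereocentre involved.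

**Step 5**
Reactants: 6 12-bromo-6α-hydroxy-13,14,15,16-tetranorlabdan-8α-yl acetate
Product: 7 12-bromo-6α,18-epoxy-13,14,15,16-tetranorlabdan-8α-yl acetate
Conditions: PhI(OAc)2, I2, cyclohexane, hν (tungsten lamp), rt
Reagents that add atoms: none
Why: Suárez hypoiodite reaction: the 6α-alkoxy radical sits in a syn-pentane contact with the equatorial 4α-methyl only, so 1,5-hydrogen transfer, iodination and ring closure functionalise C18 and fix C4 as 4α-CH2O/4β-Me.

**Step 6**
Reactants: 7 12-bromo-6α,18-epoxy-13,14,15,16-tetranorlabdan-8α-yl acetate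
Product: 8 8α-acetoxy-12-bromo-13,14,15,16-tetranorlabdan-18,6α-olide
Conditions: RuCl3·xH2O (5 mol%), NaIO4, EtOAc/MeCN/H2O, rt
Reagents that add atoms: sodium periodate (oxygen relayed through RuO4), [Na+].[O-]I(=O)(=O)=O
Why: RuO4 ether-to-lactone oxidation attacks the only ether methylene (C18), while the bromide, the tertiary acetate and all stereocentres are inert.

**Step 7**
Reactants: 9 methyl (R)-glycidate; 10 1-propynyllithium
Product: 11 methyl (2R)-2-hydroxyhex-4-ynoate
Conditions: BF3·OEt2, THF, −78 °C; aq. NH4Cl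
Reagents that add atoms: none
Why: Yamaguchi–Hirao alkynylation opens the epoxide by SN2 at the unsubstituted C3, so the C2 stereocentre (the future butenolide carbon) is carried over unchanged from the chiral pool.

**Step 8**
Reactants: 11 methyl (2R)-2-hydroxyhex-4-ynoate
Product: 13 (3R)-3-hydroxyhept-5-yn-2-one, via Weinreb amide 12 (not isolated)
Conditions: MeNH(OMe)·HCl, MeMgBr (excess), THF, −20 to 0 °C; aq. NH4Cl
Reagents that add atoms: methylmagnesium bromide, C[Mg]Br
Why: Weinreb ketone synthesis run in one pot: the amide formed in situ takes up one methyl and rests as a chelated tetrahedral adduct until quench, giving the methyl ketone without over-addition or enolisation of the α-stereocentre.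

**Step 9**
Reactants: 13 (3R)-3-hydroxyhept-5-yn-2-one
Product: 15 (5R)-5-(but-2-yn-1-yl)-4-methylfuran-2(5H)-one, via phosphoranylidene ester 14 (not isolated)
Conditions: Ph3P=C=C=O, toluene, 90 °C
Reagents that add atoms: (triphenylphosphoranylidene)ketene, O=C=C=P(c1ccccc1)(c1ccccc1)c1ccccc1
Why: The Bestmann ylide acylates the hydroxyl and the resulting ester ylide closes by intramolecular Wittig olefination onto the ketone under neutral conditions, leaving the carbinol centre intact.

**Step 10**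
Reactants: 15 (5R)-5-(but-2-yn-1-yl)-4-methylfuran-2(5H)-one
Product: 16 (2Z,4R)-3-methyloct-2-en-6-yne-1,4-diol
Conditions: i-Bu2AlH (4 equiv), CH2Cl2, −78 to 0 °C; Rochelle salt
Reagents that add atoms: none
Why: 1,2-Hydride reduction of the lactone to the diol transcribes the ring geometry into the Z olefin and gives a base-stable masked butenolide; the internal alkyne is inert at this temperature.

**Step 11**
Reactants: 16 (2Z,4R)-3-methyloct-2-en-6-yne-1,4-diol
Product: 17 (2Z,4R)-3-methyl-1,4-bis(trimethylsilyloxy)oct-2-en-6-yne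
Conditions: TMSCl, imidazole, CH2Cl2, 0 °C
Reagents that add atoms: chlorotrimethylsilane, C[Si](C)(C)Cl
Why: Silylation masks both hydroxyls for the organometallic steps, and the TMS ethers fall off later in the saponification.

**Step 12**
Reactants: 17 (2Z,4R)-3-methyl-1,4-bis(trimethylsilyloxy)oct-2-en-6-yne
Product: 19 (2Z,4R,6E)-7-iodo-3-methyl-1,4-bis(trimethylsilyloxy)octa-2,6-diene, via alkenylzirconocene chloride 18 (not isolated)
Conditions: Cp2Zr(H)Cl (2.5 equiv), THF, 50 °C; then I2, 0 °C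
Reagents that add atoms: iodine, II
Why: Syn hydrozirconation with excess Cp2Zr(H)Cl equilibrates zirconium to the less hindered methyl-bearing alkyne carbon, and iodinolysis with retention gives the (E)-2-iodoalkene.

**Step 13**
Reactants: 8 8α-acetoxy-12-bromo-13,14,15,16-tetranorlabdan-18,6α-olide; 19 (2Z,4R,6E)-7-iodo-3-methyl-1,4-bis(trimethylsilyloxy)octa-2,6-diene
Product: 21 8α-acetoxy-12-[(2Z,4R,6E)-3-methyl-1,4-bis(trimethylsilyloxy)octa-2,6-dien-7-yl]-13,14,15,16-tetranorlabdan-18,6α-olide, via alkylzinc bromide 20 (not isolated)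
Conditions: Zn dust, I2 (5 mol%), DMA, 70 °C; then 19, PdCl2(dppf) (5 mol%), THF, 45 °C
Reagents that add atoms: none
Why: Zinc insertion into the primary bromide and Negishi sp3–sp2 coupling proceed with retention at the vinyl iodide, fixing the 13E trisubstituted olefin; the acetate, lactone and silyl ethers tolerate the organozinc.

**Step 14**
Reactants: 21 8α-acetoxy-12-[(2Z,4R,6E)-3-methyl-1,4-bis(trimethylsilyloxy)octa-2,6-dien-7-yl]-13,14,15,16-tetranorlabdan-18,6α-olide
Product: 22 6α,8α-dihydroxy-12-[(2Z,4R,6E)-1,4-dihydroxy-3-methylocta-2,6-dien-7-yl]-13,14,15,16-tetranorlabdan-18-oic acid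
Conditions: KOH, MeOH/H2O, 65 °C; then 1 M HCl to pH 4, 0 °C
Reagents that add atoms: potassium hydroxide, [K+].[OH-]
Why: Saponification cleaves the tertiary acetate, the strained neopentyl lactone and both silyl ethers while the butenolide is still a base-stable enediol, so no stereocentre is at risk.

**Step 15**
Reactants: 22 6α,8α-dihydroxy-12-[(2Z,4R,6E)-1,4-dihydroxy-3-methylocta-2,6-dien-7-yl]-13,14,15,16-tetranorlabdan-18-oic acid
Product: 24 6α,8α-dihydroxy-12-{(2E)-4-[(2R)-3-methyl-5-oxo-2,5-dihydrofuran-2-yl]but-2-en-2-yl}-13,14,15,16-tetranorlabdan-18-oic acid (target), via lactol 23 (not isolated)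
Conditions: TEMPO (0.2 equiv), PhI(OAc)2 (2.5 equiv), CH2Cl2/MeCN, rt
Reagents that add atoms: none
Why: TEMPO/PhI(OAc)2 oxidative lactonisation: the primary allylic alcohol is oxidised selectively, the Z-hydroxy enal closes to the lactol and this is oxidised on to the butenolide, leaving the secondary and tertiary hydroxyls, the acid and the lactone-carbon configuration unchanged.

**Compound list**
1 | (+)-larixol, (13S)-labda-8(17),14-diene-6α,13-diol | C=C[C@@](C)(O)CC[C@@H]1[C@@]2(C)CCCC(C)(C)[C@@H]2[C@@H](O)CC1=C | starting material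
2 | 6α-hydroxy-14,15-dinorlabd-8(17)-en-13-one | CC(=O)CC[C@@H]1[C@@]2(C)CCCC(C)(C)[C@@H]2[C@@H](O)CC1=C | intermediate
3 | 8α,13-epoxy-14,15-dinorlabd-12-en-6α-ol | CC1=CC[C@@H]2[C@@]3(C)CCCC(C)(C)[C@@H]3[C@@H](O)C[C@@]2(C)O1 | intermediate
4 | 8α-acetoxy-6α-hydroxy-13,14,15,16-tetranorlabdan-12-al | O=CC[C@@H]1[C@@]2(C)CCCC(C)(C)[C@@H]2[C@@H](O)C[C@@]1(C)OC(C)=O | intermediate (not isolated)
5 | 8α-acetoxy-13,14,15,16-tetranorlabdane-6α,12-diol | OCC[C@@H]1[C@@]2(C)CCCC(C)(C)[C@@H]2[C@@H](O)C[C@@]1(C)OC(C)=O | intermediate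
6 | 12-bromo-6α-hydroxy-13,14,15,16-tetranorlabdan-8α-yl acetate | BrCC[C@@H]1[C@@]2(C)CCCC(C)(C)[C@@H]2[C@@H](O)C[C@@]1(C)OC(C)=O | intermediate
7 | 12-bromo-6α,18-epoxy-13,14,15,16-tetranorlabdan-8α-yl acetate | BrCC[C@@H]1[C@@]2(C)CCC[C@@](C)(CO3)[C@@H]2[C@@H]3C[C@@]1(C)OC(C)=O | intermediate
8 | 8α-acetoxy-12-bromo-13,14,15,16-tetranorlabdan-18,6α-olide | BrCC[C@@H]1[C@@]2(C)CCC[C@@](C)(C(=O)O3)[C@@H]2[C@@H]3C[C@@]1(C)OC(C)=O | intermediate
9 | methyl (R)-glycidate, methyl (2R)-oxirane-2-carboxylate | COC(=O)[C@H]1CO1 | starting material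
10 | 1-propynyllithium | [Li]C#CC | starting material
11 | methyl (2R)-2-hydroxyhex-4-ynoate | CC#CC[C@@H](O)C(=O)OC | intermediate
12 | (2R)-2-hydroxy-N-methoxy-N-methylhex-4-ynamide | CC#CC[C@@H](O)C(=O)N(C)OC | intermediate (not isolated)
13 | (3R)-3-hydroxyhept-5-yn-2-one | CC#CC[C@@H](O)C(C)=O | intermediate
14 | (3R)-2-oxohept-5-yn-3-yl (triphenylphosphoranylidene)acetate | CC#CC[C@@H](OC(=O)C=P(c1ccccc1)(c1ccccc1)c1ccccc1)C(C)=O | intermediate (not isolated)
15 | (5R)-5-(but-2-yn-1-yl)-4-methylfuran-2(5H)-one | CC1=CC(=O)O[C@@H]1CC#CC | intermediate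
16 | (2Z,4R)-3-methyloct-2-en-6-yne-1,4-diol | OC/C=C(C)\[C@H](O)CC#CC | intermediate
17 | (2Z,4R)-3-methyl-1,4-bis(trimethylsilyloxy)oct-2-en-6-yne | C[Si](C)(C)OC/C=C(C)\[C@H](O[Si](C)(C)C)CC#CC | intermediate
18 | chlorobis(cyclopentadienyl)[(2E,5R,6Z)-6-methyl-5,8-bis(trimethylsilyloxy)octa-2,6-dien-2-yl]zirconium | C[Si](C)(C)OC/C=C(C)\[C@H](O[Si](C)(C)C)C/C=C(\C)[Zr](Cl)(C1C=CC=C1)C1C=CC=C1 | intermediate (not isolated)
19 | (2Z,4R,6E)-7-iodo-3-methyl-1,4-bis(trimethylsilyloxy)octa-2,6-diene | C[Si](C)(C)OC/C=C(C)\[C@H](O[Si](C)(C)C)C/C=C(\C)I | intermediate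
20 | (8α-acetoxy-18,6α-olido-13,14,15,16-tetranorlabdan-12-yl)zinc bromide | Br[Zn]CC[C@@H]1[C@@]2(C)CCC[C@@](C)(C(=O)O3)[C@@H]2[C@@H]3C[C@@]1(C)OC(C)=O | intermediate (not isolated)
21 | 8α-acetoxy-12-[(2Z,4R,6E)-3-methyl-1,4-bis(trimethylsilyloxy)octa-2,6-dien-7-yl]-13,14,15,16-tetranorlabdan-18,6α-olide | C[Si](C)(C)OC/C=C(C)\[C@H](O[Si](C)(C)C)C/C=C(\C)CC[C@@H]1[C@@]2(C)CCC[C@@](C)(C(=O)O3)[C@@H]2[C@@H]3C[C@@]1(C)OC(C)=O | intermediate
22 | 6α,8α-dihydroxy-12-[(2Z,4R,6E)-1,4-dihydroxy-3-methylocta-2,6-dien-7-yl]-13,14,15,16-tetranorlabdan-18-oic acid | OC/C=C(C)\[C@H](O)C/C=C(\C)CC[C@@H]1[C@@]2(C)CCC[C@@](C)(C(=O)O)[C@@H]2[C@@H](O)C[C@@]1(C)O | intermediate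
23 | 6α,8α-dihydroxy-12-{(2E)-4-[(2R)-5-hydroxy-3-methyl-2,5-dihydrofuran-2-yl]but-2-en-2-yl}-13,14,15,16-tetranorlabdan-18-oic acid | CC1=CC(O)O[C@@H]1C/C=C(\C)CC[C@@H]1[C@@]2(C)CCC[C@@](C)(C(=O)O)[C@@H]2[C@@H](O)C[C@@]1(C)O | intermediate (not isolated)
24 | 6α,8α-dihydroxy-12-{(2E)-4-[(2R)-3-methyl-5-oxo-2,5-dihydrofuran-2-yl]but-2-en-2-yl}-13,14,15,16-tetranorlabdan-18-oic acid (CNP0387770.1) | CC1=CC(=O)O[C@@H]1C/C=C(\C)CC[C@@H]1[C@@]2(C)CCC[C@@](C)(C(=O)O)[C@@H]2[C@@H](O)C[C@@]1(C)O | target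

**Totals and risks**
Total steps: 15. Longest linear sequence: 9 (steps 1–6, then 13–15; the side-arm branch, steps 7–12 then 13–15, is equally long).

Most likely to fail, step 2: the C8 cation may instead lose a proton to ring alkenes or close to the 8-epimer. The fallback builds the C8–O bond by epoxide reduction and sets out from 1. mCPBA (NaHCO3, CH2Cl2, 0 °C) epoxidises the exocyclic alkene from the α-face to (13S)-8α,17-epoxylabd-14-ene-6α,13-diol F1. LiAlH4 opens it at C17 to (13S)-labd-14-ene-6α,8α,13-triol F2. KMnO4 degrades the vinyl carbinol to 6α,8α-dihydroxy-14,15-dinorlabdan-13-one F3, and a trace of p-TsOH over 4 Å sieves dehydrates its hemiketal, coming back at 3.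

Most likely to fail, step 5: closure of the strained, trans-bridged ether may be slow or the ether may over-oxidise. The fallback is Barton nitrite photolysis, which needs no ring closure, and sets out from 6. NOCl/pyridine gives 8α-acetoxy-12-bromo-13,14,15,16-tetranorlabdan-6α-yl nitrite F4. Irradiation (Pyrex, benzene) transfers NO to C18 and gives, after tautomerisation, 12-bromo-6α-hydroxy-18-(hydroxyimino)-13,14,15,16-tetranorlabdan-8α-yl acetate F5. NaNO2 in aqueous AcOH frees the aldehyde as 12-bromo-6α,18-epoxy-18-hydroxy-13,14,15,16-tetranorlabdan-8α-yl acetate F6, and TEMPO/PhI(OAc)2 oxidises this lactol to the lactone, coming back at 8 (7 is bypassed).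

Most likely to fail, step 13: zinc insertion next to the ester groups or the alkyl–alkenyl coupling may stall. The fallback avoids any preformed organometallic and sets out from 8 and 19: nickel-catalysed reductive cross-electrophile coupling (NiBr2(dme), 4,4'-di-tert-butyl-2,2'-bipyridine, Mn powder, NaI, DMPU, 40 °C) joins the alkyl bromide and the vinyl iodide directly and comes back at 21; no new compound arises (F0).

**Further compounds**
F1 | step 2 | (13S)-8α,17-epoxylabd-14-ene-6α,13-diol | C=C[C@@](C)(O)CC[C@@H]1[C@@]2(C)CCCC(C)(C)[C@@H]2[C@@H](O)C[C@@]1(C3)O3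
F2 | step 2 | (13S)-labd-14-ene-6α,8α,13-triol | C=C[C@@](C)(O)CC[C@@H]1[C@@]2(C)CCCC(C)(C)[C@@H]2[C@@H](O)C[C@@]1(C)O
F3 | step 2 | 6α,8α-dihydroxy-14,15-dinorlabdan-13-one | CC(=O)CC[C@@H]1[C@@]2(C)CCCC(C)(C)[C@@H]2[C@@H](O)C[C@@]1(C)O
F4 | step 5 | 8α-acetoxy-12-bromo-13,14,15,16-tetranorlabdan-6α-yl nitrite | BrCC[C@@H]1[C@@]2(C)CCCC(C)(C)[C@@H]2[C@@H](ON=O)C[C@@]1(C)OC(C)=O
F5 | step 5 | 12-bromo-6α-hydroxy-18-(hydroxyimino)-13,14,15,16-tetranorlabdan-8α-yl acetate | BrCC[C@@H]1[C@@]2(C)CCC[C@@](C)(C=NO)[C@@H]2[C@@H](O)C[C@@]1(C)OC(C)=O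
F6 | step 5 | 12-bromo-6α,18-epoxy-18-hydroxy-13,14,15,16-tetranorlabdan-8α-yl acetate | BrCC[C@@H]1[C@@]2(C)CCC[C@@](C)(C(O)O3)[C@@H]2[C@@H]3C[C@@]1(C)OC(C)=O
F0 | step 13 | none | none
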